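The route rests on cutting the C4a–C5 bond of ring A. Along the path C4–C4a–C8a–C8–C7–C6–C5 the oxygen atoms sit on alternate carbons (C4, C8a, C7, C5), so the hexasubstituted benzene ring is a folded 3,5,7-trioxo ester, and the oxygen on C8a is already O1 of the heterocycle. The precursor is therefore a β-keto methyl ester (C5–C7) that carries the (R)-configured side chain on C6, the prenyl group on C8 and a preformed cis-(2S,3R)-2,3-dimethyl-2,3-dihydropyran-4-one in place of the C8a and C4 carbonyls. One base-mediated Claisen condensation joins C4a to C5, closes ring A and aromatises it with all six substituents in place.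

Key step: step 12

Remarks on the chemistry:
- Atom labels C2–C8a follow the chromanone numbering of the target in every compound.
- The side-chain stereocentre is R in compounds 18–25. A bare 1-methyl 5-tert-butyl 3-pentylpentanedioate with the same spatial arrangement would be named 3S, because acylation of C2 changes the CIP ranking of the two ester arms.
- Precursor design: the prenyl group is placed on C8 before the pyranone is built, so no late alkylation of an ambident anion is needed. The side-chain acid is a tert-butyl ester, which resists attack by C8 and by alkoxide. Both C6–H and C8–H are acidic, so two equivalents of base are budgeted for step 12.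
- Commercial solutions of the lithium amide bases are assumed.

Step 1
Reactants: 1 (R)-4-benzyl-3-propionyloxazolidin-2-one; 2 acetaldehyde
Product: 3 (R)-4-benzyl-3-[(2R,3S)-3-hydroxy-2-methylbutanoyl]oxazolidin-2-one
Conditions: Bu2BOTf, iPr2NEt, CH2Cl2, 0 °C; 2, −78 → 0 °C; pH 7 buffer, MeOH, H2O2
Reagents that add atoms: none
Why: Evans syn aldol addition, in which the Z boron enolate reacts through a chair transition state on the face away from the benzyl group, so the (R) auxiliary should give the (2R,3S) syn adduct that becomes C3 and C2.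

Step 2
Reactants: 3 (R)-4-benzyl-3-[(2R,3S)-3-hydroxy-2-methylbutanoyl]oxazolidin-2-one
Product: 4 (2R,3S)-3-hydroxy-N-methoxy-N,2-dimethylbutanamide
Conditions: MeNH(OMe)·HCl, AlMe3, CH2Cl2, −20 °C → rt; 0.5 M HCl work-up
Reagents that add atoms: N,O-dimethylhydroxylamine hydrochloride, CNOC.Cl
Why: Weinreb transamidation with an aluminium amide, directed by the free β-hydroxyl to the exocyclic acyl group, leaves both stereocentres untouched and releases the auxiliary.

Step 3
Reactants: 4 (2R,3S)-3-hydroxy-N-methoxy-N,2-dimethylbutanamide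
Product: 5 (2R,3S)-N-methoxy-N,2-dimethyl-3-[(triethylsilyl)oxy]butanamide
Conditions: Et3SiCl, imidazole, DMF, 0 °C → rt
Reagents that add atoms: chlorotriethylsilane, CC[Si](Cl)(CC)CC
Why: Silyl ether formation on a secondary alcohol; the triethylsilyl group should survive the lithium dianion of step 6 and come off quickly under the mild acid of step 7.

Step 4
Reactants: 6 2,2,6-trimethyl-4H-1,3-dioxin-4-one; 7 acetyl chloride
Product: 8 2,2-dimethyl-6-(2-oxopropyl)-4H-1,3-dioxin-4-one
Conditions: LiN(SiMe3)2 (2 equiv), 6 (2 equiv), THF, −78 °C; 7 (1 equiv); aq. NH4Cl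
Reagents that add atoms: none
Why: Vinylogous Claisen-type γ-acylation of the lithium dienolate of the dioxinone; the dienolate is used in twofold amount because the product is more acidic than 6.

Step 5
Reactants: 8 2,2-dimethyl-6-(2-oxopropyl)-4H-1,3-dioxin-4-one; 9 prenyl bromide
Product: 10 2,2-dimethyl-6-(6-methyl-2-oxohept-5-en-3-yl)-4H-1,3-dioxin-4-one
Conditions: K2CO3, acetone, 0 °C → rt, 9 (1.0 equiv)
Reagents that add atoms: none
Why: C-alkylation of an active methylene (C8, flanked by the ketone and the vinylogous ester) with a soft allylic bromide, as for a β-keto ester; one equivalent of bromide should limit dialkylation.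

Step 6
Reactants: 10 2,2-dimethyl-6-(6-methyl-2-oxohept-5-en-3-yl)-4H-1,3-dioxin-4-one; 5 (2R,3S)-N-methoxy-N,2-dimethyl-3-[(triethylsilyl)oxy]butanamide
Product: 11 2,2-dimethyl-6-[(9R,10S)-2,9-dimethyl-6,8-dioxo-10-(triethylsilyloxy)undec-2-en-5-yl]-4H-1,3-dioxin-4-one
Conditions: LiN(iPr)2 (2.3 equiv), THF, −78 → −40 °C; 5 (0.8 equiv), −78 → −20 °C; AcOH quench
Reagents that add atoms: none
Why: Crossed Claisen-type C-acylation of a 1,3-dicarbonyl dianion at its terminal carbon (C4a) by a Weinreb amide; the chelated tetrahedral adduct holds back the ketone until work-up, so the α-stereocentre of 5 should not be exposed to base.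

Step 7
Reactants: 11 2,2-dimethyl-6-[(9R,10S)-2,9-dimethyl-6,8-dioxo-10-(triethylsilyloxy)undec-2-en-5-yl]-4H-1,3-dioxin-4-one
Product: 14 6-{1-[(2S,3R)-2,3-dimethyl-4-oxo-3,4-dihydro-2H-pyran-6-yl]-4-methylpent-3-en-1-yl}-2,2-dimethyl-4H-1,3-dioxin-4-one, via hydroxy diketone 12 (not isolated), via cyclic hemiketal 13 (not isolated)
Conditions: 48% aq. HF, MeCN, 0 °C → rt
Reagents that add atoms: none
Why: Cyclodehydration of a δ-hydroxy β-diketone: desilylation frees the C2 hydroxyl, which adds 6-exo-trig to the C8a ketone, and acid-catalysed loss of water towards C4a gives the vinylogous ester; neither C2 nor C3 is touched, so the syn aldol pattern should become the cis-2,3-dimethyl pair.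

Step 8
Reactants: 14 6-{1-[(2S,3R)-2,3-dimethyl-4-oxo-3,4-dihydro-2H-pyran-6-yl]-4-methylpent-3-en-1-yl}-2,2-dimethyl-4H-1,3-dioxin-4-one
Product: 16 methyl 4-[(2S,3R)-2,3-dimethyl-4-oxo-3,4-dihydro-2H-pyran-6-yl]-7-methyl-3-oxooct-6-enoate, via acylketene 15 (not isolated)
Conditions: MeOH/toluene (1:2), 110 °C, sealed tube
Reagents that add atoms: methanol, CO
Why: Thermal retro-hetero-Diels–Alder reaction of the dioxinone releases acetone and an acylketene, which methanol in large excess should trap as the β-keto methyl ester before any intramolecular capture.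

Step 9
Reactants: 16 methyl 4-[(2S,3R)-2,3-dimethyl-4-oxo-3,4-dihydro-2H-pyran-6-yl]-7-methyl-3-oxooct-6-enoate; 17 (E)-oct-2-enal
Product: 18 methyl 4-[(2S,3R)-2,3-dimethyl-4-oxo-3,4-dihydro-2H-pyran-6-yl]-7-methyl-3-oxo-2-[(3R)-1-oxooctan-3-yl]oct-6-enoate
Conditions: (S)-2-{bis[3,5-bis(trifluoromethyl)phenyl](trimethylsilyloxy)methyl}pyrrolidine (10 mol %), PhCO2H (10 mol %), toluene, 0 °C → rt
Reagents that add atoms: none
Why: Iminium-catalysed asymmetric Michael addition of a β-keto ester to an enal: the C6 methylene adds to the β-carbon of the E,s-trans iminium ion on the face away from the diarylsilyloxymethyl group of the (S)-catalyst, which should set the (R) centre, while the epimers at C6 and C8 are erased later.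

Step 10
Reactants: 18 methyl 4-[(2S,3R)-2,3-dimethyl-4-oxo-3,4-dihydro-2H-pyran-6-yl]-7-methyl-3-oxo-2-[(3R)-1-oxooctan-3-yl]oct-6-enoate
Product: 19 (3R)-3-{4-[(2S,3R)-2,3-dimethyl-4-oxo-3,4-dihydro-2H-pyran-6-yl]-1-methoxy-7-methyl-1,3-dioxooct-6-en-2-yl}octanoic acid
Conditions: NaClO2, NaH2PO4, 2-methylbut-2-ene (large excess), t-BuOH/H2O, 0 °C → rt
Reagents that add atoms: sodium chlorite, [Na+].[O-]Cl=O
Why: Pinnick oxidation takes the aldehyde to the acid under buffered conditions, with excess 2-methylbut-2-ene scavenging hypochlorous acid to spare the prenyl group and the enolisable positions.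

Step 11
Reactants: 19 (3R)-3-{4-[(2S,3R)-2,3-dimethyl-4-oxo-3,4-dihydro-2H-pyran-6-yl]-1-methoxy-7-methyl-1,3-dioxooct-6-en-2-yl}octanoic acid
Product: 20 tert-butyl (3R)-3-{4-[(2S,3R)-2,3-dimethyl-4-oxo-3,4-dihydro-2H-pyran-6-yl]-1-methoxy-7-methyl-1,3-dioxooct-6-en-2-yl}octanoate
Conditions: tert-butyl 2,2,2-trichloroacetimidate (3 equiv), CH2Cl2/cyclohexane, rt, no added acid
Reagents that add atoms: tert-butyl 2,2,2-trichloroacetimidate, CC(C)(C)OC(=N)C(Cl)(Cl)Cl
Why: Trichloroacetimidate esterification runs on the acidity of the carboxylic acid alone, so neither base nor strong acid should touch the β-keto ester, the prenyl group or the cis pair.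

Step 12
Reactants: 20 tert-butyl (3R)-3-{4-[(2S,3R)-2,3-dimethyl-4-oxo-3,4-dihydro-2H-pyran-6-yl]-1-methoxy-7-methyl-1,3-dioxooct-6-en-2-yl}octanoate
Product: 22 tert-butyl (3R)-3-[(2S,3R)-5,7-dihydroxy-2,3-dimethyl-8-(3-methylbut-2-en-1-yl)-4-oxo-3,4-dihydro-2H-chromen-6-yl]octanoate, via cyclohexenetrione tautomer 21 (not isolated)
Conditions: KOtBu (2.5 equiv), t-BuOH/THF (1:1), 0 → 40 °C; then 0.5 M HCl to pH 5, 0 °C
Reagents that add atoms: none
Why: tert-Butoxide removes C6–H and C8–H reversibly, and in the protic medium the C8 anion with an un-enolised C5 ester stays accessible by proton exchange; this anion is a dienolate of the vinylogous ester (charge on O4, C4a, C8 and O7), its C4a terminus adds to the C5 methyl ester, methoxide leaves, and three enolisations of 21 give the bis-phenoxide of 22, which should make the sequence irreversible. The closest known reaction type is the base-mediated Claisen (Dieckmann-type) cyclisation of 3,5,7-trioxoalkanoates to acylphloroglucinols, run here on a substrate in which one carbonyl is locked as a cyclic vinylogous ester. Ring A closes by 6-exo-trig attack on the ester; C4=C4a of the enolate lies outside the new ring (enolexo) while C8=C8a lies inside it, so the geometric demand is that of an allowed 6-(enolendo)-exo-trig closure. No stereocentre is formed, and C2 and C3 should be preserved because C4=O is part of the dienolate and later of the 5-phenoxide, so C3–H is not removed, while the side-chain centre is not acidic. The step needs Claisen rather than aldol folding and C- rather than O-acylation: the pyranone double bond holds C8 trans to C4 (C6 cannot reach C4) and cis to C4a–H, O1 already sits on C8a so the oxygens on C8a and C5 need not be told apart, and the tert-butyl ester resists attack by C8 or alkoxide. Two equivalents of base are consumed, so a small excess is used and the mixture is acidified cold to spare the ortho-prenyl phenol.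

Step 13
Reactants: 22 tert-butyl (3R)-3-[(2S,3R)-5,7-dihydroxy-2,3-dimethyl-8-(3-methylbut-2-en-1-yl)-4-oxo-3,4-dihydro-2H-chromen-6-yl]octanoate
Product: 23 tert-butyl (3R)-3-[(2S,3R)-5-hydroxy-7-methoxy-2,3-dimethyl-8-(3-methylbut-2-en-1-yl)-4-oxo-3,4-dihydro-2H-chromen-6-yl]octanoate
Conditions: Me3SiCHN2 (1.3 equiv), MeOH/toluene (1:4), 0 °C → rt
Reagents that add atoms: (trimethylsilyl)diazomethane, C[Si](C)(C)C=[N+]=[N-]
Why: O-methylation by diazomethane generated in the flask: only the free, acidic 7-OH should protonate it, the 5-OH is held in a hydrogen bond to C4=O, and no base is present that could epimerise C3.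

Step 14
Reactants: 23 tert-butyl (3R)-3-[(2S,3R)-5-hydroxy-7-methoxy-2,3-dimethyl-8-(3-methylbut-2-en-1-yl)-4-oxo-3,4-dihydro-2H-chromen-6-yl]octanoate
Product: 25 (3R)-3-[(2S,3R)-5-hydroxy-7-methoxy-2,3-dimethyl-8-(3-methylbut-2-en-1-yl)-4-oxo-3,4-dihydro-2H-chromen-6-yl]octanoic acid, via trimethylsilyl ester 24 (not isolated)
Conditions: Me3SiOTf (1.5 equiv), 2,6-lutidine (3 equiv), CH2Cl2, 0 °C → rt; aq. NaH2PO4 work-up
Reagents that add atoms: none
Why: Silyl triflate-mediated cleavage of a tert-butyl ester (O-silylation, loss of the tert-butyl cation as 2-methylpropene, hydrolysis of the silyl ester on work-up) uses no protic acid that could cyclise the prenyl group or lactonise, and no base strong enough to enolise C4.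

Compound list
1 | (R)-4-benzyl-3-propionyloxazolidin-2-one | CCC(=O)N1[C@H](Cc2ccccc2)COC1=O | starting material
2 | acetaldehyde | CC=O | starting material
3 | (R)-4-benzyl-3-[(2R,3S)-3-hydroxy-2-methylbutanoyl]oxazolidin-2-one | C[C@H](O)[C@@H](C)C(=O)N1[C@H](Cc2ccccc2)COC1=O | intermediate
4 | (2R,3S)-3-hydroxy-N-methoxy-N,2-dimethylbutanamide | C[C@H](O)[C@@H](C)C(=O)N(C)OC | intermediate
5 | (2R,3S)-N-methoxy-N,2-dimethyl-3-[(triethylsilyl)oxy]butanamide | C[C@H](O[Si](CC)(CC)CC)[C@@H](C)C(=O)N(C)OC | intermediate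
6 | 2,2,6-trimethyl-4H-1,3-dioxin-4-one | CC1=CC(=O)OC(C)(C)O1 | starting material
7 | acetyl chloride | CC(Cl)=O | starting material
8 | 2,2-dimethyl-6-(2-oxopropyl)-4H-1,3-dioxin-4-one | CC(=O)CC1=CC(=O)OC(C)(C)O1 | intermediate
9 | prenyl bromide (1-bromo-3-methylbut-2-ene) | CC(C)=CCBr | starting material
10 | 2,2-dimethyl-6-(6-methyl-2-oxohept-5-en-3-yl)-4H-1,3-dioxin-4-one (racemic at C8, enol forms) | CC(=O)C(CC=C(C)C)C1=CC(=O)OC(C)(C)O1 | intermediate
11 | 2,2-dimethyl-6-[(9R,10S)-2,9-dimethyl-6,8-dioxo-10-(triethylsilyloxy)undec-2-en-5-yl]-4H-1,3-dioxin-4-one (C8 epimers, enol forms) | C[C@H](O[Si](CC)(CC)CC)[C@@H](C)C(=O)CC(=O)C(CC=C(C)C)C1=CC(=O)OC(C)(C)O1 | intermediate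
12 | hydroxy diketone: 6-[(9R,10S)-10-hydroxy-2,9-dimethyl-6,8-dioxoundec-2-en-5-yl]-2,2-dimethyl-4H-1,3-dioxin-4-one (not isolated) | C[C@H](O)[C@@H](C)C(=O)CC(=O)C(CC=C(C)C)C1=CC(=O)OC(C)(C)O1 | intermediate
13 | cyclic hemiketal: 6-{1-[(5R,6S)-2-hydroxy-5,6-dimethyl-4-oxotetrahydro-2H-pyran-2-yl]-4-methylpent-3-en-1-yl}-2,2-dimethyl-4H-1,3-dioxin-4-one (not isolated) | CC(C)=CCC(C1=CC(=O)OC(C)(C)O1)C2(O)CC(=O)[C@H](C)[C@H](C)O2 | intermediate
14 | 6-{1-[(2S,3R)-2,3-dimethyl-4-oxo-3,4-dihydro-2H-pyran-6-yl]-4-methylpent-3-en-1-yl}-2,2-dimethyl-4H-1,3-dioxin-4-one (C8 epimers) | CC(C)=CCC(C1=CC(=O)OC(C)(C)O1)C2=CC(=O)[C@H](C)[C@H](C)O2 | intermediate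
15 | acylketene: 4-[(2S,3R)-2,3-dimethyl-4-oxo-3,4-dihydro-2H-pyran-6-yl]-7-methylocta-1,6-diene-1,3-dione (not isolated) | O=C=CC(=O)C(CC=C(C)C)C1=CC(=O)[C@H](C)[C@H](C)O1 | intermediate
16 | methyl 4-[(2S,3R)-2,3-dimethyl-4-oxo-3,4-dihydro-2H-pyran-6-yl]-7-methyl-3-oxooct-6-enoate (C8 epimers, enol forms) | COC(=O)CC(=O)C(CC=C(C)C)C1=CC(=O)[C@H](C)[C@H](C)O1 | intermediate
17 | (E)-oct-2-enal | CCCCC/C=C/C=O | starting material
18 | methyl 4-[(2S,3R)-2,3-dimethyl-4-oxo-3,4-dihydro-2H-pyran-6-yl]-7-methyl-3-oxo-2-[(3R)-1-oxooctan-3-yl]oct-6-enoate (C6 and C8 epimers; open form of a lactol equilibrium) | CCCCC[C@H](CC=O)C(C(=O)OC)C(=O)C(CC=C(C)C)C1=CC(=O)[C@H](C)[C@H](C)O1 | intermediate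
19 | (3R)-3-{4-[(2S,3R)-2,3-dimethyl-4-oxo-3,4-dihydro-2H-pyran-6-yl]-1-methoxy-7-methyl-1,3-dioxooct-6-en-2-yl}octanoic acid | CCCCC[C@H](CC(=O)O)C(C(=O)OC)C(=O)C(CC=C(C)C)C1=CC(=O)[C@H](C)[C@H](C)O1 | intermediate
20 | tert-butyl (3R)-3-{4-[(2S,3R)-2,3-dimethyl-4-oxo-3,4-dihydro-2H-pyran-6-yl]-1-methoxy-7-methyl-1,3-dioxooct-6-en-2-yl}octanoate (key-step precursor; C6 and C8 epimers, enol forms) | CCCCC[C@H](CC(=O)OC(C)(C)C)C(C(=O)OC)C(=O)C(CC=C(C)C)C1=CC(=O)[C@H](C)[C@H](C)O1 | intermediate
21 | cyclohexenetrione tautomer of 22, first Claisen product before enolisation (not isolated) | CCCCC[C@H](CC(=O)OC(C)(C)C)C1C(=O)C(CC=C(C)C)=C2O[C@@H](C)[C@@H](C)C(=O)C2C1=O | intermediate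
22 | tert-butyl (3R)-3-[(2S,3R)-5,7-dihydroxy-2,3-dimethyl-8-(3-methylbut-2-en-1-yl)-4-oxo-3,4-dihydro-2H-chromen-6-yl]octanoate (key-step product) | CCCCC[C@H](CC(=O)OC(C)(C)C)c1c(O)c2c(c(CC=C(C)C)c1O)O[C@@H](C)[C@@H](C)C2=O | intermediate
23 | tert-butyl (3R)-3-[(2S,3R)-5-hydroxy-7-methoxy-2,3-dimethyl-8-(3-methylbut-2-en-1-yl)-4-oxo-3,4-dihydro-2H-chromen-6-yl]octanoate | CCCCC[C@H](CC(=O)OC(C)(C)C)c1c(O)c2c(c(CC=C(C)C)c1OC)O[C@@H](C)[C@@H](C)C2=O | intermediate
24 | trimethylsilyl ester of 25 (not isolated) | CCCCC[C@H](CC(=O)O[Si](C)(C)C)c1c(O)c2c(c(CC=C(C)C)c1OC)O[C@@H](C)[C@@H](C)C2=O | intermediate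
25 | (3R)-3-[(2S,3R)-5-hydroxy-7-methoxy-2,3-dimethyl-8-(3-methylbut-2-en-1-yl)-4-oxo-3,4-dihydro-2H-chromen-6-yl]octanoic acid | CCCCC[C@H](CC(=O)O)c1c(O)c2c(c(CC=C(C)C)c1OC)O[C@@H](C)[C@@H](C)C2=O | target

Total step count: 14.
Longest linear sequence: 12 steps (steps 1, 2, 3, 6, 7, 8, 9, 10, 11, 12, 13, 14, from compound 1 to compound 25).

Steps most likely to fail

Step 12. Once both C6–H and C8–H are removed, the C5 ester is conjugated with the C6 enolate and crowded by the branched side chain, so C-acylation by C4a may stall. A slow reaction would leave time for erosion of the cis relationship at C3 and for alkoxide exchange at the esters. The fallback sets out from 16 and 17 and returns at 22; it forms ring A before the side chain is attached. The same Claisen closure (KOtBu, t-BuOH/THF) is run on 16, where C6 is unsubstituted, to give (2S,3R)-5,7-dihydroxy-2,3-dimethyl-8-(3-methylbut-2-en-1-yl)chroman-4-one F1. Its only free ring carbon, C6, lies between two hydroxyls and should add to the iminium ion of 17 under the catalyst of step 9 in a Friedel–Crafts-type conjugate addition on the same face. The adduct closes on the 7-oxygen to the (R)-configured lactol F2. Ag2CO3 on Celite in toluene should oxidise the lactol to the dihydrocoumarin-type lactone F3. KOtBu in t-BuOH then opens the aryl lactone to the tert-butyl ester 22.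

Step 9. The donor has two acidic sites, so addition may be divided between C6 and C8. The adduct may also be consumed by intramolecular aldol closure onto the new aldehyde, and facial control with an aliphatic enal may be weak. The fallback sets out from 16 and 17 and returns at 20; it replaces iminium catalysis by oxidative carbene catalysis at the acid oxidation level. A chiral aminoindanol-derived triazolium carbene and 3,3',5,5'-tetra-tert-butyldiphenoquinone convert 17 into an α,β-unsaturated acyl azolium. C6 of 16 adds to it and O7 then acylates, giving the (R)-configured enol δ-lactone F4; the carbene enantiomer is chosen for this centre. One equivalent of LiOtBu in THF at −40 °C should open the enol lactone to 20, which by-passes 18 and 19.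

Step 6. The second deprotonation of the prenylated keto-dioxinone may be incomplete. Proton transfer may compete with C-acylation by the branched amide, and base may trigger aldol aromatisation of the diketo-dioxinone during work-up. The fallback sets out from 5 and 10 and returns at 11; it replaces acylation by aldol addition and oxidation. iBu2AlH in CH2Cl2 at −78 °C reduces 5 to (2R,3S)-2-methyl-3-[(triethylsilyl)oxy]butanal F5. The dianion of 10 should add to this more reactive electrophile at −78 °C to give the β-hydroxy ketone F6 as a mixture at the new carbinol. Dess–Martin periodinane then oxidises F6 to 11.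

Further compounds
F1 | step 12 | (2S,3R)-5,7-dihydroxy-2,3-dimethyl-8-(3-methylbut-2-en-1-yl)chroman-4-one | CC(C)=CCc1c(O)cc(O)c2c1O[C@@H](C)[C@@H](C)C2=O
F2 | step 12 | lactol between O7 and the new C6 side chain (2-hydroxychroman ring fused at C6–C7, pentyl-bearing carbon R, lactol carbon as a mixture) | CCCCC[C@@H]1CC(O)Oc2c(CC=C(C)C)c3O[C@@H](C)[C@@H](C)C(=O)c3c(O)c21
F3 | step 12 | dihydrocoumarin-type lactone from oxidation of F2 (pentyl-bearing carbon R) | CCCCC[C@@H]1CC(=O)Oc2c(CC=C(C)C)c3O[C@@H](C)[C@@H](C)C(=O)c3c(O)c21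
F4 | step 9 | methyl (4R)-6-{1-[(2S,3R)-2,3-dimethyl-4-oxo-3,4-dihydro-2H-pyran-6-yl]-4-methylpent-3-en-1-yl}-2-oxo-4-pentyl-3,4-dihydro-2H-pyran-5-carboxylate | CCCCC[C@@H]1CC(=O)OC(C(CC=C(C)C)C2=CC(=O)[C@H](C)[C@H](C)O2)=C1C(=O)OC
F5 | step 6 | (2R,3S)-2-methyl-3-[(triethylsilyl)oxy]butanal | C[C@H](O[Si](CC)(CC)CC)[C@@H](C)C=O
F6 | step 6 | β-hydroxy ketone from the dianion of 10 and F5 (8-hydroxy analogue of 11, mixture at the new carbinol) | C[C@H](O[Si](CC)(CC)CC)[C@@H](C)C(O)CC(=O)C(CC=C(C)C)C1=CC(=O)OC(C)(C)O1
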